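Ring numbering used throughout: O1, C2 (the benzylic carbon whose aryl group is cis to the neighbouring arm), C3, C4, C5.

Numbering key: 1 syringaldehyde; 2 its pivalate; 3 benzyl propargyl ether; 4 alkynylborate complex; 5 alkynylboronate; 6 borazirconocene alkene; 7 (Z)-alkenylboronate; 8 (chloromethyl)borate complex; 9 (Z)-allylboronate; 10 borate ester; 11 syn homoallylic alcohol; 12 allyltrimethylsilane; 13 allylsilane alcohol; 14 oxocarbenium ion; 15 vinyl oxolane; 16 diol; 17 C4 aldehyde; 18 benzyl ether with free phenols; 19 target.

## Analysis of the target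

Compound 19 is a tetrahydrofuran lignan: one oxolane ring (O1, C2–C5) carrying the same 4-hydroxy-3,5-dimethoxyphenyl group on C2 and C5 and a hydroxymethyl arm on C3 and C4. All four ring carbons are stereogenic, (2S,3S,4S,5R): the aryl groups are 2,5-cis, the C3 arm is cis to the C2 aryl, and the C4 arm is trans to both the C3 arm and the C5 aryl. The constitution is symmetrical but this pattern is not, so the two halves cannot come from one dimerising operation and C3 and C4 must be handled differently. Sensitive features are the two electron-rich free phenols (oxidation; acid-promoted ionisation of the benzylic C2–O1 and C5–O1 bonds, which would scramble C2 and C5), the same benzylic C–O bonds under hydrogenolysis, and two primary alcohols. The main difficulty is stereochemical: four contiguous centres on a flexible five-membered ring, with a 2,3-cis relationship that is not the thermodynamic one and cannot be repaired after ring formation, because C2, C3 and C5 carry no acidifying group. The plan rests on C4: it bears a single carbon and is bonded to C5, which is at the aldehyde oxidation level once O1=C5 is an oxocarbenium ion. A vinyl group on C4 is what an allylsilane leaves behind when its γ-carbon attacks C5, and it is also a masked hydroxymethyl group. After cleavage to a formyl group, C4 is the one centre that can be equilibrated, and it equilibrates towards the trans,trans arrangement of the target.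

## Retrosynthetic reasoning

**19 back to 17.** No skeletal bond is cut first. The phenols are masked as pivalates, the C3 arm as a benzyl ether, and the C4 arm is raised to a formyl group; this leads through benzyl ether 18 to aldehyde 17. An acyl group on the para oxygen, with the methoxyls meta to the benzylic carbon, makes the aryl groups poor cation stabilisers. That protects C2–O1 and C5–O1 in every acidic step, and one hydride reduction removes the pivalates together with the aldehyde. The benzyl ether tells the C3 arm from the C4 arm and survives Lewis acid, oxidant, base and hydride.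

**17 back to 15.** The formyl carbon is traced to the internal carbon of a vinyl group; forward, the C=C bond of 15 is cut oxidatively through diol 16. The gain is a C4 substituent that is inert to Lewis acid and that an allylsilane can deliver. The forward reaction must cleave the alkene without touching the arenes; it then leaves C4 α to a carbonyl, where mild base can move it trans to both neighbours.

**15 back to 13 and 2.** The key disconnection cuts O1–C5 and C4–C5. C5 becomes the carbonyl carbon of aldehyde 2, the same aldehyde that supplies C2, and C4 becomes the γ-carbon of the allylsilane in 13. The two centres that cannot be corrected later, C2 and C3, then already exist in an acyclic precursor. Cutting O1–C2 or C2–C3 instead would leave the 2,3-cis relationship to be made during ring closure. Forward, the hydroxyl of 13 and aldehyde 2 must give oxocarbenium ion 14, which must close 2,5-cis.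

**13 back to 11 and 12.** The allylsilane is cut at its C=C bond into terminal alkene 11 and allyltrimethylsilane 12 (cross-metathesis). Silicon is thereby kept out of the preceding stereoselective C–C bond formation. The internal alkene carbon of 12 is the carbon that ends as the C4 hydroxymethyl group. The geometry of the new alkene is not critical, since the only centre it influences is C4.

**11 back to 2 and 9.** Cutting the bond that becomes C2–C3 gives aldehyde 2 and the (Z)-allylboronate 9. A closed six-membered transition state turns the Z geometry into the syn relationship, which is the 2,3-cis relationship of the ring, and a chiral Brønsted acid selects the aldehyde face; borate 10 is the primary product. This one step must set both C2 and C3 absolutely.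

**9 back to 7, 5 and 3.** The Z geometry of 9 must be secure. Compound 9 is therefore traced, by removal of the boron-bound methylene (1,2-metallate shift in 8), to (Z)-alkenylboronate 7. The geometry of 7 comes from syn hydrometallation of alkynylboronate 5 (through 6) and protonolysis, and 5 comes from terminal alkyne 3 through borate 4. Each step is stereospecific or has no stereochemistry, which is preferred to routes through π-allyl metal species that drift to the E isomer.

**2 back to 1.** Aldehyde 2 is the pivalate of syringaldehyde 1.

## Alternatives that were turned down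

**Alternative 1:** O1–C2 and C4–C5 are cut as a formal [3+2] union of aldehyde 2 with the donor–acceptor cyclopropane A2. Forward, Sn(OTf)2 would open A2 by attack of the aldehyde oxygen at the benzylic carbon with inversion, and the malonate carbon would close onto the carbonyl carbon to give the oxolane diester A1.
- For: the step is stereospecific at C2, leaves C3 untouched, is convergent, and annulations of this kind have a strong inherent 2,5-cis preference. On the 2,5-cis question it is stronger than the chosen route, which relies on a transition-state preference.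
- Against: A2 is an enantiopure trans-2-aryl-3-substituted cyclopropane-1,1-diester, and asymmetric cyclopropanation of a 1,2-disubstituted styrene-type alkene with a malonate carbenoid is not a dependable step. The acyloxy-substituted aryl group is a weak donor, so opening would be slow, while a stronger donor invites racemisation through an open zwitterion. The C3 substituent hinders attack at the adjacent carbon.
- Against, after the ring: A1 has two carboxyl carbons on C4. One must be excised (Krapcho-type dealkoxycarbonylation, hot and hard on aryl pivalates), C4 then set by protonation, the ester reduced and the silyl ether removed.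
- Comparison: the chosen route brings exactly one carbon to C4 as a vinyl group and corrects C4 under mild base; its precursor comes from a catalytic asymmetric allylation.

**Alternative 2:** C2–C3 is cut. Forward, Rh2(PTTL)4 (dirhodium tetrakis[N-phthaloyl-tert-leucinate]), as whichever enantiomer delivers the drawn configuration, would decompose the α-diazo ester A4, and the carbenoid at C3 would insert into the benzylic ether C–H bond five atoms away to give oxolane ester A3.
- For: a C–C bond is made at an unfunctionalised C–H position, and such insertions tend to give the kinetic 2,3-cis product, which is the relationship the target needs. The C3 carbon arrives at the carboxyl level, so no carbon is excised and no oxidative cleavage is needed. On these two points it is as strong as or stronger than the chosen route.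
- Against: A4 has a tertiary C–H on the carbon next to the carbenoid, so 1,2-hydride shift to the unsaturated ester competes. Two stereocentres already present in A4 make catalyst control a matched or mismatched case. The two aryl groups need different protection (an electron-rich benzyloxy aryl at the insertion site, a pivalate on the other). The diazo group has to be installed on a hindered, unactivated ester. The C3 ester of A3 epimerises towards 2,3-trans, the wrong direction.
- Comparison: in the chosen route the only epimerisable centre (C4) moves in the right direction, and the 2,3-cis pair is fixed in a closed-transition-state allylation at centres that cannot epimerise.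

**Alternative 3:** O1–C2, C2–C3 and C4–C5 are cut, with the old C5–carbinol bond broken in the forward direction. The (Z)-allylic anti-diol A6 and aldehyde 2 would condense under SnCl4 to an oxocarbenium ion, undergo a 2-oxonia-[3,3] shift through a chair and close by an aldol step to the formyl oxolane A5, which is the same structure as aldehyde 17.
- For: this is the shortest path after ring formation, since it reaches 17 directly and saves the metathesis and the oxidative cleavage. On step economy it is stronger than the chosen route.
- Against: A6 needs its own synthesis with two carbinol centres and a Z alkene. The intermediate acetal can ionise at either oxygen and only one mode is productive. The benzylic and allylic C–O bonds can ionise under SnCl4. The Z substituent is axial in the chair, so a boat pathway would erode the 2,3-cis relationship at centres that cannot be corrected. Enantiopurity depends on faithful chirality transfer through a reversible sigmatropic step.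
- Comparison: the chosen route sets C2 and C3 before any cation is generated and leaves to the cationic step only C5 (transition-state controlled) and C4 (correctable).

Key step: step 7

Assumption: for BINOL-derived phosphoric acids of the TRIP type the (R)-acid is taken to direct allylboronates to the Re face of aryl aldehydes, so the (S)-acid is specified for the Si-face addition needed here; if the sense were the reverse, the antipodal acid would be used with no other change.

## Route

Step 1
Reactants: 1 syringaldehyde
Product: 2 4-formyl-2,6-dimethoxyphenyl pivalate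
Conditions: PivCl, Et3N, DMAP (cat.), CH2Cl2, 0 °C → rt
Reagents that add atoms: pivaloyl chloride, CC(C)(C)C(=O)Cl
Why: DMAP-catalysed O-acylation of the phenol; the ester weakens the para oxygen as a donor for the later cationic step and is removed by hydride at the end.

Step 2
Reactants: 3 benzyl propargyl ether
Product: 5 2-[3-(benzyloxy)prop-1-yn-1-yl]-4,4,5,5-tetramethyl-1,3,2-dioxaborolane, via lithium alkynyl(isopropoxy)borate 4 (not isolated)
Conditions: n-BuLi, THF, −78 °C; 2-isopropoxy-4,4,5,5-tetramethyl-1,3,2-dioxaborolane, −78 °C; HCl in Et2O, −78 °C → rt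
Reagents that add atoms: 2-isopropoxy-4,4,5,5-tetramethyl-1,3,2-dioxaborolane, CC(C)OB1OC(C)(C)C(C)(C)O1
Why: Deprotonation of the terminal alkyne and borylation through borate 4; anhydrous acid collapses the ate complex to the alkynylboronate without protodeboronation (standard preparation of alkynyl pinacol boronates).

Step 3
Reactants: 5 2-[3-(benzyloxy)prop-1-yn-1-yl]-4,4,5,5-tetramethyl-1,3,2-dioxaborolane
Product: 7 2-[(Z)-3-(benzyloxy)prop-1-en-1-yl]-4,4,5,5-tetramethyl-1,3,2-dioxaborolane, via 1,1-borazirconocene alkene 6 (not isolated)
Conditions: Cp2Zr(H)Cl, THF, rt; then H2O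
Reagents that add atoms: none
Why: Schwartz hydrozirconation adds Zr–H syn across the alkyne with zirconium on the boron-bearing carbon; protonolysis of the C–Zr bond of 6 with retention leaves boron and the CH2OBn group cis, which is the Z-alkenylboronate.

Step 4
Reactants: 7 2-[(Z)-3-(benzyloxy)prop-1-en-1-yl]-4,4,5,5-tetramethyl-1,3,2-dioxaborolane
Product: 9 2-[(Z)-4-(benzyloxy)but-2-en-1-yl]-4,4,5,5-tetramethyl-1,3,2-dioxaborolane, via (chloromethyl)borate complex 8 (not isolated)
Conditions: BrCH2Cl, n-BuLi, THF, −78 °C → rt
Reagents that add atoms: bromochloromethane, ClCBr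
Why: Matteson homologation: chloromethyllithium made in the flask adds to boron, and 1,2-migration of the alkenyl group in 8 with loss of chloride inserts CH2 into the C–B bond with retention of the Z geometry.

Step 5
Reactants: 2 4-formyl-2,6-dimethoxyphenyl pivalate; 9 2-[(Z)-4-(benzyloxy)but-2-en-1-yl]-4,4,5,5-tetramethyl-1,3,2-dioxaborolane
Product: 11 4-[(1S,2S)-2-[(benzyloxy)methyl]-1-hydroxybut-3-en-1-yl]-2,6-dimethoxyphenyl pivalate, via pinacol borate ester 10 (not isolated)
Conditions: (S)-TRIP [(S)-3,3'-bis(2,4,6-triisopropylphenyl)-1,1'-binaphthyl-2,2'-diyl hydrogen phosphate] (5 mol%), 4 Å MS, toluene, −30 °C; then aq. NaHCO3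
Reagents that add atoms: none
Why: Chiral phosphoric acid-catalysed allylboration through a closed chair transition state: the aryl group equatorial and the Z-CH2OBn group axial give the syn pair, and the (S)-acid, hydrogen-bonded to a boronate oxygen and the formyl hydrogen, exposes the Si face, so that the carbinol carbon and its neighbour are both formed S.

Step 6
Reactants: 11 4-[(1S,2S)-2-[(benzyloxy)methyl]-1-hydroxybut-3-en-1-yl]-2,6-dimethoxyphenyl pivalate; 12 allyltrimethylsilane
Product: 13 4-[(1S,2S,3E)-2-[(benzyloxy)methyl]-1-hydroxy-5-(trimethylsilyl)pent-3-en-1-yl]-2,6-dimethoxyphenyl pivalate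
Conditions: 12 (excess), second-generation Grubbs catalyst RuCl2(=CHPh)(H2IMes)(PCy3) (5 mol%), CH2Cl2, 40 °C
Reagents that add atoms: none
Why: Olefin cross-metathesis of a hindered terminal alkene with an excess of the unhindered allylsilane; the E isomer should predominate, and any Z isomer of 13 need not be removed because both converge in steps 7 and 8.

Step 7
Reactants: 13 4-[(1S,2S,3E)-2-[(benzyloxy)methyl]-1-hydroxy-5-(trimethylsilyl)pent-3-en-1-yl]-2,6-dimethoxyphenyl pivalate; 2 4-formyl-2,6-dimethoxyphenyl pivalate
Product: 15 (2S,3S,4R,5R)-3-[(benzyloxy)methyl]-2,5-bis[3,5-dimethoxy-4-(pivaloyloxy)phenyl]-4-vinyloxolane, via (E)-oxocarbenium ion 14 (not isolated)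
Conditions: BF3·OEt2 (1.2 equiv), CH2Cl2, −78 → −30 °C; aq. NaHCO3
Reagents that add atoms: none
Why: BF3·OEt2 promotes hemiacetal formation between the hydroxyl of 13 and aldehyde 2 and ionises it to the (E)-oxocarbenium ion 14 (O1=C5). The γ-carbon of the allylsilane (C4) adds to C5 while the C–Si bond stabilises the developing β-cation, and loss of silicon leaves the vinyl group on C4; this is the intramolecular Hosomi–Sakurai (silyl-Prins type) condensation known for 5-silylpent-3-en-1-ols and aldehydes giving 3-vinyloxolanes. The oxolane closes in a 5-endo-trig mode at O1=C5 (both atoms end up in the ring), with the alkene exocyclic to the forming ring. C5 is set by an envelope transition state in which the C2 aryl and the C5 aryl of the E ion are both pseudo-equatorial, which gives the 2,5-cis ring. C4 is set by allylic 1,3-strain: H3 lies in the alkene plane, so C5 bonds to the alkene face away from the C3 arm and the vinyl group ends trans to the C3 arm and to the C5 aryl. C2 and C3 are carried unchanged from 13. The selectivity the step needs is 2,5-cis; it is secured by the E geometry of 14 and by the acyloxy-deactivated aryl groups, which disfavour ionisation of the benzylic C–O bonds. The C4 outcome and the alkene geometry of 13 are not critical because C4 is equilibrated at aldehyde 17.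

Step 8
Reactants: 15 (2S,3S,4R,5R)-3-[(benzyloxy)methyl]-2,5-bis[3,5-dimethoxy-4-(pivaloyloxy)phenyl]-4-vinyloxolane
Product: 17 (2S,3S,4R,5R)-3-[(benzyloxy)methyl]-2,5-bis[3,5-dimethoxy-4-(pivaloyloxy)phenyl]-4-formyloxolane, via vicinal diol 16 (not isolated)
Conditions: OsO4 (2 mol%), NaIO4, 2,6-lutidine, 1,4-dioxane/H2O (3:1), rt; then DBU (cat.), CH2Cl2, rt
Reagents that add atoms: osmium tetroxide, O=[Os](=O)(=O)=O (catalytic oxygen carrier); sodium periodate, [Na+].[O-]I(=O)(=O)=O (stoichiometric oxygen source)
Why: Johnson–Lemieux oxidation (osmium-catalysed dihydroxylation to 16, then periodate glycol cleavage) leaves the arenes untouched; C4 is now α to the formyl group, and catalytic DBU equilibrates any cis material through the enol to the isomer trans to both the C3 and the C5 substituent.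

Step 9
Reactants: 17 (2S,3S,4R,5R)-3-[(benzyloxy)methyl]-2,5-bis[3,5-dimethoxy-4-(pivaloyloxy)phenyl]-4-formyloxolane
Product: 18 (2S,3S,4S,5R)-3-[(benzyloxy)methyl]-4-(hydroxymethyl)-2,5-bis(4-hydroxy-3,5-dimethoxyphenyl)oxolane
Conditions: LiAlH4 (excess), THF, 0 °C → rt; aq. potassium sodium tartrate
Reagents that add atoms: none
Why: LiAlH4 reduces the aldehyde to the C4 hydroxymethyl group and cleaves both aryl pivalates by acyl reduction in one operation; no stereocentre is touched.

Step 10
Reactants: 18 (2S,3S,4S,5R)-3-[(benzyloxy)methyl]-4-(hydroxymethyl)-2,5-bis(4-hydroxy-3,5-dimethoxyphenyl)oxolane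
Product: 19 [(2S,3S,4S,5R)-2,5-bis(4-hydroxy-3,5-dimethoxyphenyl)oxolane-3,4-diyl]dimethanol
Conditions: H2 (1 atm), Pd/C (10%), EtOAc/MeOH, rt
Reagents that add atoms: none
Why: Hydrogenolysis of the primary benzyl ether over Pd/C under neutral conditions should be faster than cleavage of the ring benzylic C–O bonds, and the work-up is a filtration.

## Compound list

1 | syringaldehyde (4-hydroxy-3,5-dimethoxybenzaldehyde) | COc1cc(C=O)cc(OC)c1O | starting material
2 | 4-formyl-2,6-dimethoxyphenyl pivalate | COc1cc(C=O)cc(OC)c1OC(=O)C(C)(C)C | intermediate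
3 | benzyl propargyl ether, [(prop-2-yn-1-yloxy)methyl]benzene | C#CCOCc1ccccc1 | starting material
4 | lithium [3-(benzyloxy)prop-1-yn-1-yl](isopropoxy)(pinacolato)borate | [Li+].CC(C)O[B-]1(C#CCOCc2ccccc2)OC(C)(C)C(C)(C)O1 | intermediate
5 | 2-[3-(benzyloxy)prop-1-yn-1-yl]-4,4,5,5-tetramethyl-1,3,2-dioxaborolane | CC1(C)OB(C#CCOCc2ccccc2)OC1(C)C | intermediate
6 | chlorobis(cyclopentadienyl)[(E)-3-(benzyloxy)-1-(4,4,5,5-tetramethyl-1,3,2-dioxaborolan-2-yl)prop-1-en-1-yl]zirconium (cyclopentadienyl rings drawn σ-bonded in the SMILES) | CC1(C)OB(/C(=C\COCc2ccccc2)[Zr](Cl)(C2C=CC=C2)C2C=CC=C2)OC1(C)C | intermediate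
7 | 2-[(Z)-3-(benzyloxy)prop-1-en-1-yl]-4,4,5,5-tetramethyl-1,3,2-dioxaborolane | CC1(C)OB(/C=C\COCc2ccccc2)OC1(C)C | intermediate
8 | lithium [(Z)-3-(benzyloxy)prop-1-en-1-yl](chloromethyl)(pinacolato)borate | [Li+].ClC[B-]1(/C=C\COCc2ccccc2)OC(C)(C)C(C)(C)O1 | intermediate
9 | 2-[(Z)-4-(benzyloxy)but-2-en-1-yl]-4,4,5,5-tetramethyl-1,3,2-dioxaborolane | CC1(C)OB(C/C=C\COCc2ccccc2)OC1(C)C | intermediate
10 | 4-[(1S,2S)-2-[(benzyloxy)methyl]-1-[(4,4,5,5-tetramethyl-1,3,2-dioxaborolan-2-yl)oxy]but-3-en-1-yl]-2,6-dimethoxyphenyl pivalate | C=C[C@@H](COCc1ccccc1)[C@H](OB1OC(C)(C)C(C)(C)O1)c1cc(OC)c(OC(=O)C(C)(C)C)c(OC)c1 | intermediate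
11 | 4-[(1S,2S)-2-[(benzyloxy)methyl]-1-hydroxybut-3-en-1-yl]-2,6-dimethoxyphenyl pivalate (syn) | C=C[C@@H](COCc1ccccc1)[C@H](O)c1cc(OC)c(OC(=O)C(C)(C)C)c(OC)c1 | intermediate
12 | allyltrimethylsilane | C=CC[Si](C)(C)C | starting material
13 | 4-[(1S,2S,3E)-2-[(benzyloxy)methyl]-1-hydroxy-5-(trimethylsilyl)pent-3-en-1-yl]-2,6-dimethoxyphenyl pivalate | C[Si](C)(C)C/C=C/[C@@H](COCc1ccccc1)[C@H](O)c1cc(OC)c(OC(=O)C(C)(C)C)c(OC)c1 | intermediate
14 | (E)-oxocarbenium ion from 13 and 2: the carbinol oxygen of 13 doubly bonded to the former formyl carbon of 2 | C[Si](C)(C)C/C=C/[C@@H](COCc1ccccc1)[C@H](/[O+]=C/c1cc(OC)c(OC(=O)C(C)(C)C)c(OC)c1)c1cc(OC)c(OC(=O)C(C)(C)C)c(OC)c1 | intermediate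
15 | (2S,3S,4R,5R)-3-[(benzyloxy)methyl]-2,5-bis[3,5-dimethoxy-4-(pivaloyloxy)phenyl]-4-vinyloxolane (2,5-cis, 2,3-cis, 3,4-trans, 4,5-trans) | COc1cc([C@H]2O[C@@H](c3cc(OC)c(OC(=O)C(C)(C)C)c(OC)c3)[C@H](C=C)[C@H]2COCc2ccccc2)cc(OC)c1OC(=O)C(C)(C)C | intermediate
16 | 1,2-diol from dihydroxylation of the vinyl group of 15: C4 carries CH(OH)CH2OH, both epimers at the new carbinol carbon | COc1cc([C@H]2O[C@@H](c3cc(OC)c(OC(=O)C(C)(C)C)c(OC)c3)[C@H](C(O)CO)[C@H]2COCc2ccccc2)cc(OC)c1OC(=O)C(C)(C)C | intermediate
17 | (2S,3S,4R,5R)-3-[(benzyloxy)methyl]-2,5-bis[3,5-dimethoxy-4-(pivaloyloxy)phenyl]-4-formyloxolane (formyl trans to both neighbours) | COc1cc([C@H]2O[C@@H](c3cc(OC)c(OC(=O)C(C)(C)C)c(OC)c3)[C@H](C=O)[C@H]2COCc2ccccc2)cc(OC)c1OC(=O)C(C)(C)C | intermediate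
18 | (2S,3S,4S,5R)-3-[(benzyloxy)methyl]-4-(hydroxymethyl)-2,5-bis(4-hydroxy-3,5-dimethoxyphenyl)oxolane | COc1cc([C@H]2O[C@@H](c3cc(OC)c(O)c(OC)c3)[C@H](CO)[C@H]2COCc2ccccc2)cc(OC)c1O | intermediate
19 | [(2S,3S,4S,5R)-2,5-bis(4-hydroxy-3,5-dimethoxyphenyl)oxolane-3,4-diyl]dimethanol | COc1cc([C@H]2O[C@@H](c3cc(OC)c(O)c(OC)c3)[C@H](CO)[C@H]2CO)cc(OC)c1O | target

## Step count and risk

Total step count: 10. Longest linear sequence: 9 steps (3 to 19, steps 2 to 10); step 1 is a side branch whose product 2 enters the main line twice.

**Step 7 (key step).** Two things are most likely to go wrong.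
- Incomplete 2,5-cis control: the C3 arm is cis to the C2 aryl and must sit pseudo-axial in the envelope that holds both aryl groups pseudo-equatorial, so the competing envelope is not far above it.
- Loss of precursor before the oxocarbenium ion forms: ionisation of the benzylic C2–OH, or protodesilylation of the allylsilane by adventitious protic acid.

Fallback: from 13, the hydroxyl is silylated (TMSCl, imidazole, CH2Cl2) to 4-[(1S,2S,3E)-2-[(benzyloxy)methyl]-5-(trimethylsilyl)-1-[(trimethylsilyl)oxy]pent-3-en-1-yl]-2,6-dimethoxyphenyl pivalate F1. F1 is combined with aldehyde 2 under catalytic trimethylsilyl triflate in CH2Cl2 at −78 °C. This is the silyl-modified Sakurai variant, in which the oxocarbenium ion arises by silyl transfer, with no free hydroxyl, no water and no strong protic acid. It rejoins the route at 15.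

**Step 5.** Facial and syn/anti control may be eroded, because the Z substituent is axial in the chair and carries an ether oxygen that can compete for the catalyst. The reaction may also be slow, which lets the uncatalysed racemic pathway contribute. Fallback: a Lewis-base-catalysed allylation at silicon, setting out from aldehyde 2.
- Commercial (Z)-4-(benzyloxy)but-2-en-1-ol F2 is converted with MsCl, LiCl and 2,4,6-collidine in DMF at 0 °C into (Z)-1-(benzyloxy)-4-chlorobut-2-ene F3.
- F3 is silylated with HSiCl3, CuCl (cat.) and iPr2NEt in Et2O, with retention of geometry, to trichloro[(Z)-4-(benzyloxy)but-2-en-1-yl]silane F4.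
- F4 adds to 2 in CH2Cl2 at −78 °C under a chiral bisphosphoramide Lewis base (the enantiomer giving Si-face addition), through a closed chair at hexacoordinate silicon that again turns Z into syn.
- Aqueous NaHCO3 work-up returns the route at 11.

**Step 6.** The metathesis may be sluggish, because the alkene sits next to a branched allylic carbon and a free hydroxyl. Self-metathesis of 12 and catalyst decomposition with double-bond migration would then compete. Fallback: the alkene is joined to silicon intramolecularly, setting out from 11.
- Silylation with allyl(chloro)dimethylsilane, Et3N and DMAP gives 4-[(1S,2S)-1-{[allyl(dimethyl)silyl]oxy}-2-[(benzyloxy)methyl]but-3-en-1-yl]-2,6-dimethoxyphenyl pivalate F5.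
- Ring-closing metathesis with the second-generation Grubbs catalyst RuCl2(=CHPh)(H2IMes)(PCy3) gives the cyclic (Z)-allylsiloxane 4-[(6S,7S)-6-[(benzyloxy)methyl]-2,2-dimethyl-1-oxa-2-silacyclohept-4-en-7-yl]-2,6-dimethoxyphenyl pivalate F6.
- F6 condenses with aldehyde 2 under BF3·OEt2 in CH2Cl2 at −78 °C by the same oxocarbenium–allylsilane closure, with the Si–O bond cleaved, and comes back to the route at 15 without passing through 13.

**Step 8.** Base treatment may trigger β-elimination of O1 from the enolate of 17, opening the ring at C5–O1 to an enal. Reclosure would not be guaranteed and C5 would be put at risk. Fallback: from 15, the crude periodate cleavage mixture is reduced in the same flask with NaBH4, with no base treatment. The product is (2S,3S,4S,5R)-3-[(benzyloxy)methyl]-4-(hydroxymethyl)-2,5-bis[3,5-dimethoxy-4-(pivaloyloxy)phenyl]oxolane F7, with the pivalates intact. LiAlH4 in THF then returns the route at 18. This path gives up the correction of C4 and relies on step 7 setting it directly.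

**Step 10.** Over-reduction is the risk: hydrogenolysis of the ring benzylic C–O bonds at the electron-rich free-phenol stage, or slow debenzylation through catalyst poisoning by the phenols. Fallback: the benzyl group is removed without hydrogen and before the phenols are unmasked, setting out from 17.
- NaBH4 in MeOH/THF gives the alcohol (2S,3S,4S,5R)-3-[(benzyloxy)methyl]-4-(hydroxymethyl)-2,5-bis[3,5-dimethoxy-4-(pivaloyloxy)phenyl]oxolane F7.
- BCl3 with pentamethylbenzene as cation scavenger in CH2Cl2 at −78 °C cleaves the benzyl ether to (2S,3S,4S,5R)-3,4-bis(hydroxymethyl)-2,5-bis[3,5-dimethoxy-4-(pivaloyloxy)phenyl]oxolane F8; the deactivated aryl groups protect the ring C–O bonds.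
- K2CO3 in MeOH removes the pivalates and comes back to the route at 19.

## Further compounds

F1 | step 7 | 4-[(1S,2S,3E)-2-[(benzyloxy)methyl]-5-(trimethylsilyl)-1-[(trimethylsilyl)oxy]pent-3-en-1-yl]-2,6-dimethoxyphenyl pivalate | C[Si](C)(C)C/C=C/[C@@H](COCc1ccccc1)[C@H](O[Si](C)(C)C)c1cc(OC)c(OC(=O)C(C)(C)C)c(OC)c1
F2 | step 5 | (Z)-4-(benzyloxy)but-2-en-1-ol | OC/C=C\COCc1ccccc1
F3 | step 5 | (Z)-1-(benzyloxy)-4-chlorobut-2-ene | ClC/C=C\COCc1ccccc1
F4 | step 5 | trichloro[(Z)-4-(benzyloxy)but-2-en-1-yl]silane | Cl[Si](Cl)(Cl)C/C=C\COCc1ccccc1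
F5 | step 6 | 4-[(1S,2S)-1-{[allyl(dimethyl)silyl]oxy}-2-[(benzyloxy)methyl]but-3-en-1-yl]-2,6-dimethoxyphenyl pivalate | C=C[C@@H](COCc1ccccc1)[C@H](O[Si](C)(C)CC=C)c1cc(OC)c(OC(=O)C(C)(C)C)c(OC)c1
F6 | step 6 | 4-[(6S,7S)-6-[(benzyloxy)methyl]-2,2-dimethyl-1-oxa-2-silacyclohept-4-en-7-yl]-2,6-dimethoxyphenyl pivalate | C[Si]1(C)C/C=C\[C@@H](COCc2ccccc2)[C@H](O1)c1cc(OC)c(OC(=O)C(C)(C)C)c(OC)c1
F7 | step 8 | (2S,3S,4S,5R)-3-[(benzyloxy)methyl]-4-(hydroxymethyl)-2,5-bis[3,5-dimethoxy-4-(pivaloyloxy)phenyl]oxolane | COc1cc([C@H]2O[C@@H](c3cc(OC)c(OC(=O)C(C)(C)C)c(OC)c3)[C@H](CO)[C@H]2COCc2ccccc2)cc(OC)c1OC(=O)C(C)(C)C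
F8 | step 10 | (2S,3S,4S,5R)-3,4-bis(hydroxymethyl)-2,5-bis[3,5-dimethoxy-4-(pivaloyloxy)phenyl]oxolane | COc1cc([C@H]2O[C@@H](c3cc(OC)c(OC(=O)C(C)(C)C)c(OC)c3)[C@H](CO)[C@H]2CO)cc(OC)c1OC(=O)C(C)(C)C
A1 | alternative 1 | dimethyl 2,5-cis-3-[(tert-butyldimethylsilyloxy)methyl]-2,5-bis[3,5-dimethoxy-4-(pivaloyloxy)phenyl]oxolane-4,4-dicarboxylate (target numbering) | COc1cc([C@H]2O[C@@H](c3cc(OC)c(OC(=O)C(C)(C)C)c(OC)c3)C(C(=O)OC)(C(=O)OC)[C@H]2CO[Si](C)(C)C(C)(C)C)cc(OC)c1OC(=O)C(C)(C)C
A2 | alternative 1 | dimethyl trans-2-[3,5-dimethoxy-4-(pivaloyloxy)phenyl]-3-[(tert-butyldimethylsilyloxy)methyl]cyclopropane-1,1-dicarboxylate, single enantiomer | COc1cc([C@H]2[C@H](CO[Si](C)(C)C(C)(C)C)C2(C(=O)OC)C(=O)OC)cc(OC)c1OC(=O)C(C)(C)C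
A3 | alternative 2 | methyl 2,5-cis-2-[4-(benzyloxy)-3,5-dimethoxyphenyl]-4-[(tert-butyldimethylsilyloxy)methyl]-5-[3,5-dimethoxy-4-(pivaloyloxy)phenyl]oxolane-3-carboxylate | COc1cc([C@H]2O[C@@H](c3cc(OC)c(OC(=O)C(C)(C)C)c(OC)c3)[C@H](CO[Si](C)(C)C(C)(C)C)[C@H]2C(=O)OC)cc(OC)c1OCc1ccccc1
A4 | alternative 2 | methyl 4-{[4-(benzyloxy)-3,5-dimethoxybenzyl]oxy}-3-[(tert-butyldimethylsilyloxy)methyl]-2-diazo-4-[3,5-dimethoxy-4-(pivaloyloxy)phenyl]butanoate | COC(=O)C(=[N+]=[N-])[C@@H](CO[Si](C)(C)C(C)(C)C)[C@@H](OCc1cc(OC)c(OCc2ccccc2)c(OC)c1)c1cc(OC)c(OC(=O)C(C)(C)C)c(OC)c1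
A5 | alternative 3 | 2,5-cis-3-[(benzyloxy)methyl]-2,5-bis[3,5-dimethoxy-4-(pivaloyloxy)phenyl]oxolane-4-carbaldehyde (target numbering; same structure as 17) | COc1cc([C@H]2O[C@@H](c3cc(OC)c(OC(=O)C(C)(C)C)c(OC)c3)[C@H](C=O)[C@H]2COCc2ccccc2)cc(OC)c1OC(=O)C(C)(C)C
A6 | alternative 3 | (1S,2R,3Z)-5-(benzyloxy)-1-[3,5-dimethoxy-4-(pivaloyloxy)phenyl]pent-3-ene-1,2-diol (anti) | O[C@@H](c1cc(OC)c(OC(=O)C(C)(C)C)c(OC)c1)[C@H](O)/C=C\COCc1ccccc1
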